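**Retrosynthetic overview**
- The target is opened to its bis-ynoate diol (Lindlar semi-hydrogenation last, giving both Z-enoates), then to the bis-TBS ether, then by a twofold Michael disconnection to (S)-6-methyloxane-2,4-dione and two molecules of a 14-membered (E)-ene-dione macrodiolide. This step makes both C–C bonds to the quaternary carbon and both C9 stereocentres.
- The 14-membered ene-dione comes from a one-carbon ring expansion of a 13-membered β-keto macrodiolide (zinc carbenoid, 1,2-acyl shift through a cyclopropanolate), with iodination and elimination in the same flask.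
- The 13-membered ring comes from acylketene macrolactonisation of a tert-butyl β-keto ester seco-alcohol. That is the ester of tert-butyl (S)-6-hydroxy-3-oxoheptanoate ((S)-γ-valerolactone + tert-butyl acetate) with a (4R,5S)-4,5-bis(silyloxy)hex-2-ynoic acid (ethyl (S)-lactate + propiolic acid, Felkin–Anh addition).
- The six-membered keto-lactone comes from methyl (S)-3-hydroxybutanoate and tert-butyl acetate (Claisen condensation, then acid lactonisation).
- Ring order: the 13-membered ring is closed and then enlarged to the 14-membered ring; the six-membered ring is made separately; the three rings are joined in the double Michael step.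

Assumption: the SMILES is read as drawn, with two identical macrocycles (3Z,5R,6S,9R,14S), lactone carbon 6S, and a quaternary lactone carbon that is not a stereocentre because its two ring substituents are identical.
Assumption: one of the two pseudo-enantiomeric cinchona catalysts for step 10 is taken as matched with the peripheral-attack bias of the macrocycle; which of them is not assigned in advance.

**Route**

Step 1
Reactants: 1 ethyl (S)-lactate [ethyl (2S)-2-hydroxypropanoate]
Product: 2 ethyl (2S)-2-(triethylsilyloxy)propanoate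
Conditions: TESCl, imidazole, CH2Cl2, 0 °C to rt
Reagents that add atoms: chlorotriethylsilane, CC[Si](Cl)(CC)CC
Why: Standard O-silylation of a secondary alcohol that leaves the lactate stereocentre (future C6 of each macrocycle) untouched, with TES chosen so that it can later be removed beside a TBS ether.

Step 2
Reactants: 2 ethyl (2S)-2-(triethylsilyloxy)propanoate
Product: 3 (2S)-2-(triethylsilyloxy)propanal
Conditions: i-Bu2AlH (1.05 equiv), CH2Cl2, −78 °C; aq. potassium sodium tartrate (KNaC4H4O6)
Reagents that add atoms: none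
Why: Half-reduction of the ester through the aluminium hemiacetal that is stable at −78 °C (i-Bu2AlH ester-to-aldehyde reduction) gives the configurationally intact α-silyloxy aldehyde, which is used crude.

Step 3
Reactants: 3 (2S)-2-(triethylsilyloxy)propanal; 4 propiolic acid
Product: 7 (4R,5S)-4-(tert-butyldimethylsilyloxy)-5-(triethylsilyloxy)hex-2-ynoic acid, via dilithium alkoxide carboxylate 5 (not isolated), via silyl ester 6 (not isolated)
Conditions: 4 (1.5 equiv), n-BuLi (3.0 equiv), THF/DMPU, −78 °C; then 3, −78 °C; then TBSOTf (3.5 equiv), −78 to 0 °C; K2CO3, MeOH/H2O, rt; NaH2PO4 to pH 4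
Reagents that add atoms: tert-butyldimethylsilyl trifluoromethanesulfonate, CC(C)(C)[Si](C)(C)OS(=O)(=O)C(F)(F)F
Why: Acetylide addition of dilithiated propiolic acid to the α-silyloxy aldehyde follows the polar Felkin–Anh model (Re-face attack anti to the OTES group) and sets C4 as R, i.e. the anti 4,5-dioxygenation (dr about 4–5:1 expected, minor epimer removed by chromatography here or after step 5), while the lithium alkoxide is silylated in the same flask and the silyl ester is cleaved in the basic work-up.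

Step 4
Reactants: 8 (S)-γ-valerolactone [(5S)-5-methyloxolan-2-one]; 9 tert-butyl acetate
Product: 10 tert-butyl (6S)-6-hydroxy-3-oxoheptanoate
Conditions: 9 (2.2 equiv), LiN(i-Pr)2 (2.2 equiv), THF, −78 °C; then 8, −78 to −40 °C; aq. NH4Cl
Reagents that add atoms: none
Why: Claisen-type acylation of the tert-butyl acetate lithium enolate by the lactone opens the ring to the hydroxy β-keto ester (the second equivalent of enolate deprotonates the product and stops over-addition) without touching the stereocentre that becomes C14.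

Step 5
Reactants: 7 (4R,5S)-4-(tert-butyldimethylsilyloxy)-5-(triethylsilyloxy)hex-2-ynoic acid; 10 tert-butyl (6S)-6-hydroxy-3-oxoheptanoate
Product: 11 tert-butyl (6S)-6-{[(4R,5S)-4-(tert-butyldimethylsilyloxy)-5-(triethylsilyloxy)hex-2-ynoyl]oxy}-3-oxoheptanoate
Conditions: DCC (1.2 equiv), DMAP (0.1 equiv), CH2Cl2, −20 to 0 °C
Reagents that add atoms: none
Why: Steglich esterification acylates the open-chain secondary alcohol of 10 (in equilibrium with its hemiketal) with retention at the carbinol carbon, and low temperature with only catalytic DMAP keeps the ynoic acid from conjugate addition.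

Step 6
Reactants: 11 tert-butyl (6S)-6-{[(4R,5S)-4-(tert-butyldimethylsilyloxy)-5-(triethylsilyloxy)hex-2-ynoyl]oxy}-3-oxoheptanoate
Product: 12 tert-butyl (6S)-6-{[(4R,5S)-4-(tert-butyldimethylsilyloxy)-5-hydroxyhex-2-ynoyl]oxy}-3-oxoheptanoate
Conditions: PPTS (0.2 equiv), MeOH, 0 °C to rt
Reagents that add atoms: none
Why: Acid-catalysed methanolysis (selective desilylation) cleaves the secondary TES ether far faster than the secondary TBS ether, and the linear alkyne prevents the freed 5-OH from lactonising onto the ynoate.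

Step 7
Reactants: 12 tert-butyl (6S)-6-{[(4R,5S)-4-(tert-butyldimethylsilyloxy)-5-hydroxyhex-2-ynoyl]oxy}-3-oxoheptanoate
Product: 14 (5R,6S,13S)-5-(tert-butyldimethylsilyloxy)-6,13-dimethyl-1,7-dioxacyclotridec-3-yne-2,8,10-trione, via acylketene 13 (not isolated)
Conditions: syringe-pump addition (8 h) into toluene at 110 °C, final 0.5 mM, N2 sweep
Reagents that add atoms: none
Why: Thermolysis of the tert-butyl β-keto ester expels tert-butanol to give an acylketene that is trapped by the C6 hydroxyl at high dilution (acylketene macrolactonisation) under neutral conditions that spare the silyl ether and the ynoate and touch no stereocentre.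

Step 8
Reactants: 14 (5R,6S,13S)-5-(tert-butyldimethylsilyloxy)-6,13-dimethyl-1,7-dioxacyclotridec-3-yne-2,8,10-trione
Product: 17 (5R,6S,9E,14S)-5-(tert-butyldimethylsilyloxy)-6,14-dimethyl-1,7-dioxacyclotetradec-9-en-3-yne-2,8,11-trione, via ethylzinc enolate 15 (not isolated), via α-iodo lactone 16 (not isolated)
Conditions: Et2Zn (5 equiv), CH2I2 (5 equiv), CH2Cl2, 0 °C to rt, 1 h; I2 to persistent colour, 0 °C; aq. Na2S2O3; then DBU (1.5 equiv), CH2Cl2, 0 °C
Reagents that add atoms: diiodomethane, ICI; iodine, II (stays only in intermediate 16)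
Why: Zinc-carbenoid chain extension of the β-keto lactone (tandem chain extension–iodination–elimination) methylenates the zinc enolate to a donor–acceptor cyclopropanolate that fragments with a 1,2-acyl shift, inserting CH2 between C9 and the ketone and enlarging the ring from 13 to 14 members, after which the C9 zinc species is iodinated and dehydroiodinated (E1cB) to the (E)-ene-dione while the electron-poor ynoate stays inert to the carbenoid.

Step 9
Reactants: 18 methyl (3S)-3-hydroxybutanoate; 9 tert-butyl acetate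
Product: 20 (6S)-6-methyloxane-2,4-dione, via hydroxy keto ester 19 (not isolated)
Conditions: 9 (3.5 equiv), LiN(i-Pr)2 (3.5 equiv), THF, −78 to −20 °C; aq. NH4Cl; crude in TFA/CH2Cl2 (1:4), rt
Reagents that add atoms: none
Why: Crossed Claisen condensation of the hydroxy ester (as its alkoxide) with excess tert-butyl lithioacetate, followed by acid cleavage of the tert-butyl ester and δ-lactonisation, gives the cyclic β-keto lactone with the carbinol stereocentre retained as S.

Step 10
Reactants: 17 (5R,6S,9E,14S)-5-(tert-butyldimethylsilyloxy)-6,14-dimethyl-1,7-dioxacyclotetradec-9-en-3-yne-2,8,11-trione (2.2 equiv); 20 (6S)-6-methyloxane-2,4-dione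
Product: 22 (6S)-3,3-bis[(5R,6S,9R,14S)-5-(tert-butyldimethylsilyloxy)-6,14-dimethyl-2,8,11-trioxo-1,7-dioxacyclotetradec-3-yn-9-yl]-6-methyloxane-2,4-dione, via mono-adduct 21 (not isolated)
Conditions: cinchona squaramide of the matched hand (from 3,5-bis(trifluoromethyl)benzylamine, squaric acid and 9-amino-9-deoxy-epi-quinidine or 9-amino-9-deoxy-epi-quinine; 10 mol%), CH2Cl2 (0.3 M in 17), 4 Å MS, rt 6 h, then 40 °C, 48 h
Reagents that add atoms: none
Why: Proposed new method: a catalyst-relayed twofold Michael addition in which the tertiary amine of the bifunctional squaramide deprotonates the acidic cyclic β-keto lactone 20 and then its still acidic mono-adduct 21, while the squaramide N–H groups bind the C11 ketone of ene-dione 17, so that the lactone C3 adds twice at C9 (β to the ketone, α to the ester), the second, slower addition being driven by the doubly activated acceptor and giving the quaternary carbon; each C9 is attacked on its exposed Si face (peripheral attack on the macrocycle, reinforced by the catalyst) to give R at both new CH centres, the quaternary carbon is not stereogenic because the two substituents are identical, and the hindered γ-silyloxy ynoates are far poorer acceptors than the ene-dione; the closest known chemistry is the cinchona-squaramide Michael addition of cyclic 1,3-dicarbonyls to enones and 4-oxo-enoates and the quaternary-centre-forming Michael addition of 2-substituted cyclic 1,3-diones to enones, neither of which has been shown as a double addition to a macrocyclic acceptor.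

Step 11
Reactants: 22 (6S)-3,3-bis[(5R,6S,9R,14S)-5-(tert-butyldimethylsilyloxy)-6,14-dimethyl-2,8,11-trioxo-1,7-dioxacyclotetradec-3-yn-9-yl]-6-methyloxane-2,4-dione
Product: 23 (6S)-3,3-bis[(5R,6S,9R,14S)-5-hydroxy-6,14-dimethyl-2,8,11-trioxo-1,7-dioxacyclotetradec-3-yn-9-yl]-6-methyloxane-2,4-dione
Conditions: HF·pyridine, pyridine, THF, 0 °C to rt
Reagents that add atoms: none
Why: Fluoride-mediated desilylation of the two secondary TBS ethers under buffered, weakly acidic conditions avoids base-induced isomerisation of the γ-hydroxy ynoates and retro-Claisen opening of the non-enolisable β-keto lactone.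

Step 12
Reactants: 23 (6S)-3,3-bis[(5R,6S,9R,14S)-5-hydroxy-6,14-dimethyl-2,8,11-trioxo-1,7-dioxacyclotetradec-3-yn-9-yl]-6-methyloxane-2,4-dione
Product: 24 (6S)-3,3-bis[(3Z,5R,6S,9R,14S)-5-hydroxy-6,14-dimethyl-2,8,11-trioxo-1,7-dioxacyclotetradec-3-en-9-yl]-6-methyloxane-2,4-dione (CNP0083691.2)
Conditions: H2 (1 atm), Pd/CaCO3 poisoned with Pb(OAc)2 (5 wt% Pd), quinoline, EtOAc, rt, stopped after 2 equiv H2
Reagents that add atoms: none
Why: Lindlar semi-hydrogenation adds H2 syn to each ynoate and so gives both (Z)-enoates, and running it last under neutral conditions keeps the lactonisation-prone (Z)-γ-hydroxy enoates away from acid and base while ketones and esters are untouched.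

**Compound list**

1 | ethyl (S)-lactate | C[C@H](O)C(=O)OCC | starting material
2 | ethyl (2S)-2-(triethylsilyloxy)propanoate | C[C@H](O[Si](CC)(CC)CC)C(=O)OCC | intermediate
3 | (2S)-2-(triethylsilyloxy)propanal | C[C@H](O[Si](CC)(CC)CC)C=O | intermediate
4 | propiolic acid | C#CC(=O)O | starting material
5 | dilithium (4R,5S)-4-oxido-5-(triethylsilyloxy)hex-2-ynoate | C[C@H](O[Si](CC)(CC)CC)[C@H]([O-])C#CC(=O)[O-].[Li+].[Li+] | intermediate
6 | tert-butyldimethylsilyl (4R,5S)-4-(tert-butyldimethylsilyloxy)-5-(triethylsilyloxy)hex-2-ynoate | C[C@H](O[Si](CC)(CC)CC)[C@H](O[Si](C)(C)C(C)(C)C)C#CC(=O)O[Si](C)(C)C(C)(C)C | intermediate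
7 | (4R,5S)-4-(tert-butyldimethylsilyloxy)-5-(triethylsilyloxy)hex-2-ynoic acid | C[C@H](O[Si](CC)(CC)CC)[C@H](O[Si](C)(C)C(C)(C)C)C#CC(=O)O | intermediate
8 | (S)-γ-valerolactone | C[C@H]1CCC(=O)O1 | starting material
9 | tert-butyl acetate | CC(=O)OC(C)(C)C | starting material
10 | tert-butyl (6S)-6-hydroxy-3-oxoheptanoate | C[C@H](O)CCC(=O)CC(=O)OC(C)(C)C | intermediate
11 | tert-butyl (6S)-6-{[(4R,5S)-4-(tert-butyldimethylsilyloxy)-5-(triethylsilyloxy)hex-2-ynoyl]oxy}-3-oxoheptanoate | C[C@H](O[Si](CC)(CC)CC)[C@H](O[Si](C)(C)C(C)(C)C)C#CC(=O)O[C@@H](C)CCC(=O)CC(=O)OC(C)(C)C | intermediate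
12 | tert-butyl (6S)-6-{[(4R,5S)-4-(tert-butyldimethylsilyloxy)-5-hydroxyhex-2-ynoyl]oxy}-3-oxoheptanoate | C[C@H](O)[C@H](O[Si](C)(C)C(C)(C)C)C#CC(=O)O[C@@H](C)CCC(=O)CC(=O)OC(C)(C)C | intermediate
13 | (2S)-5,7-dioxohept-6-en-2-yl (4R,5S)-4-(tert-butyldimethylsilyloxy)-5-hydroxyhex-2-ynoate (acylketene) | C[C@H](O)[C@H](O[Si](C)(C)C(C)(C)C)C#CC(=O)O[C@@H](C)CCC(=O)C=C=O | intermediate
14 | (5R,6S,13S)-5-(tert-butyldimethylsilyloxy)-6,13-dimethyl-1,7-dioxacyclotridec-3-yne-2,8,10-trione | C[C@@H]1OC(=O)CC(=O)CC[C@H](C)OC(=O)C#C[C@H]1O[Si](C)(C)C(C)(C)C | intermediate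
15 | (5R,6S,14S)-5-(tert-butyldimethylsilyloxy)-9-(ethylzincio)-6,14-dimethyl-1,7-dioxacyclotetradec-3-yne-2,8,11-trione (zinc enolate drawn in its carbon-bound form, C9 undefined) | C[C@@H]1OC(=O)C([Zn]CC)CC(=O)CC[C@H](C)OC(=O)C#C[C@H]1O[Si](C)(C)C(C)(C)C | intermediate
16 | (5R,6S,14S)-5-(tert-butyldimethylsilyloxy)-9-iodo-6,14-dimethyl-1,7-dioxacyclotetradec-3-yne-2,8,11-trione (C9 epimers) | C[C@@H]1OC(=O)C(I)CC(=O)CC[C@H](C)OC(=O)C#C[C@H]1O[Si](C)(C)C(C)(C)C | intermediate
17 | (5R,6S,9E,14S)-5-(tert-butyldimethylsilyloxy)-6,14-dimethyl-1,7-dioxacyclotetradec-9-en-3-yne-2,8,11-trione | C[C@@H]1OC(=O)/C=C/C(=O)CC[C@H](C)OC(=O)C#C[C@H]1O[Si](C)(C)C(C)(C)C | intermediate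
18 | methyl (3S)-3-hydroxybutanoate | C[C@H](O)CC(=O)OC | starting material
19 | tert-butyl (5S)-5-hydroxy-3-oxohexanoate | C[C@H](O)CC(=O)CC(=O)OC(C)(C)C | intermediate
20 | (6S)-6-methyloxane-2,4-dione | C[C@H]1CC(=O)CC(=O)O1 | intermediate
21 | (6S)-3-[(5R,6S,9R,14S)-5-(tert-butyldimethylsilyloxy)-6,14-dimethyl-2,8,11-trioxo-1,7-dioxacyclotetradec-3-yn-9-yl]-6-methyloxane-2,4-dione (lactone C3 epimerisable, largely enol) | C[C@@H]1OC(=O)[C@@H](C2C(=O)C[C@H](C)OC2=O)CC(=O)CC[C@H](C)OC(=O)C#C[C@H]1O[Si](C)(C)C(C)(C)C | intermediate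
22 | (6S)-3,3-bis[(5R,6S,9R,14S)-5-(tert-butyldimethylsilyloxy)-6,14-dimethyl-2,8,11-trioxo-1,7-dioxacyclotetradec-3-yn-9-yl]-6-methyloxane-2,4-dione | C[C@@H]1OC(=O)[C@@H](C2([C@H]3CC(=O)CC[C@H](C)OC(=O)C#C[C@@H](O[Si](C)(C)C(C)(C)C)[C@H](C)OC3=O)C(=O)C[C@H](C)OC2=O)CC(=O)CC[C@H](C)OC(=O)C#C[C@H]1O[Si](C)(C)C(C)(C)C | intermediate
23 | (6S)-3,3-bis[(5R,6S,9R,14S)-5-hydroxy-6,14-dimethyl-2,8,11-trioxo-1,7-dioxacyclotetradec-3-yn-9-yl]-6-methyloxane-2,4-dione | C[C@@H]1OC(=O)[C@@H](C2([C@H]3CC(=O)CC[C@H](C)OC(=O)C#C[C@@H](O)[C@H](C)OC3=O)C(=O)C[C@H](C)OC2=O)CC(=O)CC[C@H](C)OC(=O)C#C[C@H]1O | intermediate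
24 | (6S)-3,3-bis[(3Z,5R,6S,9R,14S)-5-hydroxy-6,14-dimethyl-2,8,11-trioxo-1,7-dioxacyclotetradec-3-en-9-yl]-6-methyloxane-2,4-dione | C[C@@H]1OC(=O)[C@@H](C2([C@H]3CC(=O)CC[C@H](C)OC(=O)/C=C\[C@@H](O)[C@H](C)OC3=O)C(=O)C[C@H](C)OC2=O)CC(=O)CC[C@H](C)OC(=O)/C=C\[C@H]1O | target

**Step count**
Total: 12 steps. Longest linear sequence: 10 steps (1, 2, 3, 5, 6, 7, 8, 10, 11, 12); steps 4 and 9 are side branches.

**Three steps most likely to fail**

Step 10 (the proposed new double Michael addition). The second addition has to build a quaternary carbon between two macrocycles, the mono-adduct can rest as a cyclic hemiketal, retro-Michael may erode the C9 configuration, and the facial sense rests on matching the catalyst to the macrocycle. The fallback uses known chemistry, sets out from 17 and 20 and comes back at 22. Compound 20 (1.5 equiv) is added to one equivalent of 17 with Et3N (10 mol%) in CH2Cl2, the ordinary Michael addition of a cyclic 1,3-dicarbonyl to an enone, and the mono-adduct 21 is isolated and its C9 epimers separated. Its enol is silylated (TMSCl, Et3N, CH2Cl2, 0 °C) to give (6S)-3-[(5R,6S,9R,14S)-5-(tert-butyldimethylsilyloxy)-6,14-dimethyl-2,8,11-trioxo-1,7-dioxacyclotetradec-3-yn-9-yl]-6-methyl-4-(trimethylsilyloxy)-5,6-dihydro-2H-pyran-2-one F1. A Mukaiyama–Michael reaction of this tetrasubstituted silyl enol ether with a second equivalent of 17 (TiCl4, CH2Cl2, −78 °C) then forges the quaternary carbon and gives 22 after aqueous work-up.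

Step 8 (ring expansion on the functionalised macrocycle). The carbenoid, iodine and DBU all meet a strained 13-membered ring that carries an ynoate. The fallback sets out from 10 and 7 and comes back at 17; it moves the one-carbon homologation to the simple acyclic β-keto ester and closes the ring by carboxyl activation. Compound 10 is treated with Et2Zn/CH2I2, then I2, then DBU to give tert-butyl (2E,7S)-7-hydroxy-4-oxooct-2-enoate F5. This is esterified with acid 7 (DCC, catalytic DMAP) to tert-butyl (2E,7S)-7-{[(4R,5S)-4-(tert-butyldimethylsilyloxy)-5-(triethylsilyloxy)hex-2-ynoyl]oxy}-4-oxooct-2-enoate F6. PPTS in MeOH removes the TES group to give tert-butyl (2E,7S)-7-{[(4R,5S)-4-(tert-butyldimethylsilyloxy)-5-hydroxyhex-2-ynoyl]oxy}-4-oxooct-2-enoate F7. TMSOTf/2,6-lutidine followed by aqueous work-up cleaves the tert-butyl ester to (2E,7S)-7-{[(4R,5S)-4-(tert-butyldimethylsilyloxy)-5-hydroxyhex-2-ynoyl]oxy}-4-oxooct-2-enoic acid F8. Shiina macrolactonisation (2-methyl-6-nitrobenzoic anhydride, DMAP, CH2Cl2, 1 mM) then gives 17.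

Step 7 (macrolactonisation). Acylketene formation from a tert-butyl ester is slower than from a dioxinone, and oligomerisation or decarboxylative loss can compete. The fallback sets out from 7 and 8 and comes back at 14; it closes the ring at the ynoate ester after the β-keto ester has been made by a Claisen reaction. PPTS in MeOH converts 7 into (4R,5S)-4-(tert-butyldimethylsilyloxy)-5-hydroxyhex-2-ynoic acid F2. Ac2O/pyridine with aqueous work-up gives (4R,5S)-5-acetoxy-4-(tert-butyldimethylsilyloxy)hex-2-ynoic acid F3. Its dilithio derivative (LiN(i-Pr)2, 2.1 equiv, THF, −78 °C; carboxylate plus acetate enolate, two equivalents per lactone) is acylated by lactone 8, as in step 4, to give (4R,5S)-4-(tert-butyldimethylsilyloxy)-5-{[(6S)-6-hydroxy-3-oxoheptanoyl]oxy}hex-2-ynoic acid F4. Shiina macrolactonisation (2-methyl-6-nitrobenzoic anhydride, DMAP, CH2Cl2, 1 mM) then gives 14.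

**Further compounds**

F1 | step 10 | (6S)-3-[(5R,6S,9R,14S)-5-(tert-butyldimethylsilyloxy)-6,14-dimethyl-2,8,11-trioxo-1,7-dioxacyclotetradec-3-yn-9-yl]-6-methyl-4-(trimethylsilyloxy)-5,6-dihydro-2H-pyran-2-one | C[C@@H]1OC(=O)[C@@H](C2=C(O[Si](C)(C)C)C[C@H](C)OC2=O)CC(=O)CC[C@H](C)OC(=O)C#C[C@H]1O[Si](C)(C)C(C)(C)C
F2 | step 7 | (4R,5S)-4-(tert-butyldimethylsilyloxy)-5-hydroxyhex-2-ynoic acid | C[C@H](O)[C@H](O[Si](C)(C)C(C)(C)C)C#CC(=O)O
F3 | step 7 | (4R,5S)-5-acetoxy-4-(tert-butyldimethylsilyloxy)hex-2-ynoic acid | C[C@H](OC(C)=O)[C@H](O[Si](C)(C)C(C)(C)C)C#CC(=O)O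
F4 | step 7 | (4R,5S)-4-(tert-butyldimethylsilyloxy)-5-{[(6S)-6-hydroxy-3-oxoheptanoyl]oxy}hex-2-ynoic acid | C[C@H](O)CCC(=O)CC(=O)O[C@@H](C)[C@H](O[Si](C)(C)C(C)(C)C)C#CC(=O)O
F5 | step 8 | tert-butyl (2E,7S)-7-hydroxy-4-oxooct-2-enoate | C[C@H](O)CCC(=O)/C=C/C(=O)OC(C)(C)C
F6 | step 8 | tert-butyl (2E,7S)-7-{[(4R,5S)-4-(tert-butyldimethylsilyloxy)-5-(triethylsilyloxy)hex-2-ynoyl]oxy}-4-oxooct-2-enoate | C[C@H](O[Si](CC)(CC)CC)[C@H](O[Si](C)(C)C(C)(C)C)C#CC(=O)O[C@@H](C)CCC(=O)/C=C/C(=O)OC(C)(C)C
F7 | step 8 | tert-butyl (2E,7S)-7-{[(4R,5S)-4-(tert-butyldimethylsilyloxy)-5-hydroxyhex-2-ynoyl]oxy}-4-oxooct-2-enoate | C[C@H](O)[C@H](O[Si](C)(C)C(C)(C)C)C#CC(=O)O[C@@H](C)CCC(=O)/C=C/C(=O)OC(C)(C)C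
F8 | step 8 | (2E,7S)-7-{[(4R,5S)-4-(tert-butyldimethylsilyloxy)-5-hydroxyhex-2-ynoyl]oxy}-4-oxooct-2-enoic acid | C[C@H](O)[C@H](O[Si](C)(C)C(C)(C)C)C#CC(=O)O[C@@H](C)CCC(=O)/C=C/C(=O)O
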